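The route installs all four ring A bromines last, after the diaryl ether has been made between two unhindered rings. Every carbon from C3 to C6 of ring A sits ortho or para to an oxygen substituent (the hydroxyl on C1 or the aryloxy oxygen on C2). One exhaustive electrophilic bromination of 2-(2-nitrophenoxy)phenol should therefore form all four C–Br bonds at once. Ring B is spared because C2' carries a deactivating nitro group where the last bromine will stand. The precursor is the mono-(2-nitrophenyl) ether of catechol with its phenol free. Afterwards the phenol is capped as a methyl ether, the nitro group becomes bromine by reduction and Sandmeyer exchange, and the cap is removed.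

Key step: step 2

Remark: ring A is the phenol ring (C1 bears the hydroxyl, C2 the ether oxygen) and ring B is the ring that ends as 2-bromophenyl (primed numbers, C1' on oxygen). The target has no stereocentre, so no step has to set one.

Step 1
Reactants: 1 catechol; 2 1-fluoro-2-nitrobenzene
Product: 3 2-(2-nitrophenoxy)phenol
Conditions: 1 (3 equiv), K2CO3 (1.5 equiv), DMF, N2, 50 °C; aq. HCl work-up
Reagents that add atoms: none
Why: Nucleophilic aromatic substitution (SNAr) of fluoride by the catechol monoanion through a Meisenheimer adduct stabilised by the ortho nitro group; the excess of catechol and the mild temperature should hold the reaction at the mono-ether, short of a second arylation or displacement of nitrite to a dibenzodioxin.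

Step 2
Reactants: 3 2-(2-nitrophenoxy)phenol; 4 bromine
Product: 8 3,4,5,6-tetrabromo-2-(2-nitrophenoxy)phenol, via monobromide 5 (not isolated), via dibromide 6 (not isolated), via tribromide 7 (not isolated)
Conditions: Br2 (4.4 equiv), dry AcOH, 20 °C, then Fe powder (5 mol %), 60 °C; aq. NaHSO3 quench
Reagents that add atoms: bromine (compound 4), BrBr
Why: Bromine, polarised by acetic acid and for the last crowded positions by FeBr3 formed from the iron, should attack ring A four times by the arenium (SEAr) pathway, in the expected order C4 (para to the C1 hydroxyl), C6 (ortho to it), C5 (para to the C2 ether oxygen) and C3 (ortho to it), each arenium ion being stabilised by an oxygen lone pair before it loses a proton. The closest known reaction type is the exhaustive electrophilic bromination of catechol to tetrabromocatechol and of catechol monoethers such as guaiacol to their tetrabromides. No ring closes and no stereocentre is created, so neither a closure mode nor a stereocontrolling element is involved. The selectivity needed is between the rings: ring A reacts because it carries the free hydroxyl, whereas ring B is deactivated as a whole by its nitro group and the lone pair of its ether oxygen is drained further as ring A takes up bromine, so ring B should remain less reactive than benzene. A small excess of bromine, exclusion of water and the hydrogensulfite quench should guard against a fifth bromine and against oxidative loss of the aryl ether.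

Step 3
Reactants: 8 3,4,5,6-tetrabromo-2-(2-nitrophenoxy)phenol
Product: 9 1,2,3,4-tetrabromo-5-methoxy-6-(2-nitrophenoxy)benzene
Conditions: MeI (1.5 equiv), K2CO3 (2 equiv), DMF, 25 °C
Reagents that add atoms: iodomethane, CI
Why: Williamson O-methylation (SN2) of the acidic tetrabromophenoxide; the methyl cap keeps the phenol away from nitrous acid (Zincke-type nitro-debromination) and from ring closure onto the later diazonium ion, and unlike an ester of so acidic a phenol it cannot migrate to the aniline formed in step 4.

Step 4
Reactants: 9 1,2,3,4-tetrabromo-5-methoxy-6-(2-nitrophenoxy)benzene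
Product: 10 2-(2,3,4,5-tetrabromo-6-methoxyphenoxy)aniline
Conditions: Fe powder (5 equiv), AcOH/EtOH 1:1, 60 °C
Reagents that add atoms: none
Why: Béchamp-type dissolving-metal reduction, in which zerovalent iron in acetic acid delivers six electrons to the nitro group through the nitroso and hydroxylamine stages and leaves aryl C–Br bonds and both ethers intact, which catalytic hydrogenation would not guarantee.

Step 5
Reactants: 10 2-(2,3,4,5-tetrabromo-6-methoxyphenoxy)aniline
Product: 12 1,2,3,4-tetrabromo-5-(2-bromophenoxy)-6-methoxybenzene, via diazonium bromide 11 (not isolated)
Conditions: NaNO2 (1.2 equiv), 48% aq. HBr, MeCN, 0 °C; then CuBr (1 equiv), 48% aq. HBr, 0 → 60 °C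
Reagents that add atoms: hydrogen bromide, Br (source of the new ring B bromine and of the counter-ion of 11); sodium nitrite, [Na+].[O-]N=O (its nitrogen stays only in intermediate 11 and leaves as N2)
Why: Diazotisation followed by Sandmeyer bromination, in which monovalent copper (CuBr) reduces the diazonium ion to an aryl radical with loss of N2 and the radical takes bromine from the CuBr2 so formed, regenerating CuBr; the fully substituted, methyl-capped ring A offers no site for azo coupling, and the high bromide and copper concentration should outrun radical cyclisation onto ring A.

Step 6
Reactants: 12 1,2,3,4-tetrabromo-5-(2-bromophenoxy)-6-methoxybenzene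
Product: 14 3,4,5,6-tetrabromo-2-(2-bromophenoxy)phenol, via aryloxydibromoborane 13 (not isolated)
Conditions: BBr3 (3 equiv), CH2Cl2, −78 → 20 °C; then H2O
Reagents that add atoms: boron tribromide, BrB(Br)Br (boron and bromine stay only in intermediate 13; on going to 14 only hydrogen from water is added)
Why: Lewis-acid cleavage of an aryl methyl ether, in which BBr3 binds the methoxy oxygen and bromide removes the methyl group by SN2 to give the aryl borate that water hydrolyses; the diaryl ether has no sp3 carbon to attack and the aryl bromides are inert.

Compound list
1 | catechol (benzene-1,2-diol) | Oc1ccccc1O | starting material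
2 | 1-fluoro-2-nitrobenzene | [O-][N+](=O)c1ccccc1F | starting material
3 | 2-(2-nitrophenoxy)phenol | Oc1ccccc1Oc1ccccc1[N+](=O)[O-] | intermediate
4 | bromine | BrBr | starting material
5 | 4-bromo-2-(2-nitrophenoxy)phenol | Oc1ccc(Br)cc1Oc1ccccc1[N+](=O)[O-] | intermediate (not isolated)
6 | 4,6-dibromo-2-(2-nitrophenoxy)phenol | Oc1c(Br)cc(Br)cc1Oc1ccccc1[N+](=O)[O-] | intermediate (not isolated)
7 | 4,5,6-tribromo-2-(2-nitrophenoxy)phenol | Oc1c(Br)c(Br)c(Br)cc1Oc1ccccc1[N+](=O)[O-] | intermediate (not isolated)
8 | 3,4,5,6-tetrabromo-2-(2-nitrophenoxy)phenol | Oc1c(Br)c(Br)c(Br)c(Br)c1Oc1ccccc1[N+](=O)[O-] | intermediate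
9 | 1,2,3,4-tetrabromo-5-methoxy-6-(2-nitrophenoxy)benzene | COc1c(Br)c(Br)c(Br)c(Br)c1Oc1ccccc1[N+](=O)[O-] | intermediate
10 | 2-(2,3,4,5-tetrabromo-6-methoxyphenoxy)aniline | COc1c(Br)c(Br)c(Br)c(Br)c1Oc1ccccc1N | intermediate
11 | 2-(2,3,4,5-tetrabromo-6-methoxyphenoxy)benzenediazonium bromide | COc1c(Br)c(Br)c(Br)c(Br)c1Oc1ccccc1[N+]#N.[Br-] | intermediate (not isolated)
12 | 1,2,3,4-tetrabromo-5-(2-bromophenoxy)-6-methoxybenzene | COc1c(Br)c(Br)c(Br)c(Br)c1Oc1ccccc1Br | intermediate
13 | dibromo[3,4,5,6-tetrabromo-2-(2-bromophenoxy)phenoxy]borane | BrB(Br)Oc1c(Br)c(Br)c(Br)c(Br)c1Oc1ccccc1Br | intermediate (not isolated)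
14 | 3,4,5,6-tetrabromo-2-(2-bromophenoxy)phenol | Oc1c(Br)c(Br)c(Br)c(Br)c1Oc1ccccc1Br | target

Total step count: 6. Longest linear sequence: 6 steps (catechol to 14).

Steps most likely to fail

Step 2. The substitution may stall at the tribromide stage, because the last site (C3) is crowded and activated only by an electron-poor aryloxy oxygen. Forcing it may then let bromine reach ring B or oxidise the phenol with loss of the aryl ether. The fallback reverses the order of events and uses known chemistry. It sets out from catechol 1, which is brominated exhaustively with bromine 4 in acetic acid to 3,4,5,6-tetrabromobenzene-1,2-diol F1. The dianion of F1 (K2CO3, DMSO, about 70 °C) is then mono-arylated by 2 in an SNAr reaction. The remaining, weakly nucleophilic and hindered phenoxide should resist a second arylation. This comes back to the route at 8.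

Step 5. The lipophilic amine may diazotise incompletely in the aqueous acid. The aryl radical may also be lost to hydrogen abstraction or to ipso cyclisation onto ring A with expulsion of bromine. The fallback separates diazotisation from halide delivery. It sets out from 10, which is diazotised as before; the diazonium ion is trapped with pyrrolidine and K2CO3 as the isolable (E)-1-{[2-(2,3,4,5-tetrabromo-6-methoxyphenoxy)phenyl]diazenyl}pyrrolidine F2. The purified triazene is then heated with bromotrimethylsilane in dry acetonitrile at about 60 °C, which releases the diazonium ion in the presence of bromide without copper or water. This comes back to the route at 12.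

Step 1. The mono-ether phenoxide may be arylated a second time, the catecholate may be oxidised by adventitious air, or the product may cyclise with loss of nitrite. The fallback replaces statistical control by a protecting group. It sets out from 2, which is condensed with commercial 2-methoxyphenol (guaiacol, COc1ccccc1O) under K2CO3 in DMF to 1-methoxy-2-(2-nitrophenoxy)benzene F3. The methyl ether is then cleaved with BBr3 in CH2Cl2. This comes back to the route at 3.

Further compounds
F1 | step 2 | 3,4,5,6-tetrabromobenzene-1,2-diol | Oc1c(O)c(Br)c(Br)c(Br)c1Br
F2 | step 5 | (E)-1-{[2-(2,3,4,5-tetrabromo-6-methoxyphenoxy)phenyl]diazenyl}pyrrolidine | COc1c(Br)c(Br)c(Br)c(Br)c1Oc1ccccc1/N=N/N1CCCC1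
F3 | step 1 | 1-methoxy-2-(2-nitrophenoxy)benzene | COc1ccccc1Oc1ccccc1[N+](=O)[O-]
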